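A direct plan would keep all five rings aromatic throughout and use ring C as a double electrophile. The A–B phenol A2 and the D–E phenol A3 would displace, one after the other, the two fluorides of 4,5-difluoro-3-methoxyphthalaldehyde A1. The two formyl groups of the resulting dialdehyde A4 would then become ring C hydroxyls by a double Dakin oxidation, and the methyl ethers would be cleaved last. Its weakest steps would be:
- the ordered displacement of two neighbouring fluorides, because both are para to a formyl group, so the site order would rest on small electronic and steric differences, with a di-ortho-substituted phenoxide beside base-sensitive ortho-formyl groups;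
- the double Dakin oxidation of an ortho-dialdehyde, which would be prone to phthalide or anhydride formation and to over-oxidation of the electron-rich rings;
- the multi-step preparation of A1, which would add length but no complexity.

Ring C (C1 bears the ring B oxygen, C2 is H, C3–C5 bear OH, C6 bears the ring D oxygen) would be made last, from non-aromatic carbon: C3–C6 from squaric acid and C1–C2 from an aryl ethynyl ether. The key step, a thermal cyclobutenone–ynol ether benzannulation, would join the A–B and D–E halves and close ring C in one operation. It exploits the five contiguous oxygens and single hydrogen of ring C: the C1, C4, C5 and C6 oxygens ride in on the partners and the C3 hydroxyl is the ketene carbonyl. No C–O bond is formed at ring C, so the fluoride displacements, the dialdehyde and its Dakin oxidation have no counterpart.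

Key step: step 11

Remark: rings are lettered A to E from the 2,4,6-trihydroxyphenyl end. The target is achiral; the stereocentres of 19, 20, 22 and 24 are racemic and vanish when ring C becomes aromatic.

Step 1
Reactants: 1 2,4,6-trimethoxyphenol; 2 4-bromo-2,6-dimethoxybenzaldehyde
Product: 3 2,6-dimethoxy-4-(2,4,6-trimethoxyphenoxy)benzaldehyde
Conditions: CuI (10 mol%), picolinic acid (20 mol%), K3PO4, DMSO, 90 °C, Ar
Reagents that add atoms: none
Why: Ullmann-type C–O coupling, in which the CuI–picolinic acid system accepts the di-ortho-substituted phenol and the bromide is unhindered and activated by its para formyl group.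

Step 2
Reactants: 3 2,6-dimethoxy-4-(2,4,6-trimethoxyphenoxy)benzaldehyde
Product: 5 2,6-dimethoxy-4-(2,4,6-trimethoxyphenoxy)phenol, via aryl formate 4 (not isolated)
Conditions: mCPBA, CH2Cl2, 0 °C to rt; aq Na2S2O3; then K2CO3 (cat.), MeOH, rt, Ar
Reagents that add atoms: 3-chloroperoxybenzoic acid, OOC(=O)c1cccc(Cl)c1
Why: Dakin-type Baeyer–Villiger oxidation of a single, electron-rich benzaldehyde, in which the aryl group with two ortho methoxy groups migrates in preference to hydride, followed by methanolysis of the formate.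

Step 3
Reactants: 5 2,6-dimethoxy-4-(2,4,6-trimethoxyphenoxy)phenol
Product: 6 2-{[(E)-1,2-dichloroethenyl]oxy}-1,3-dimethoxy-5-(2,4,6-trimethoxyphenoxy)benzene
Conditions: trichloroethylene (2 equiv), K2CO3, DMF, 70 °C, Ar
Reagents that add atoms: trichloroethylene, ClC=C(Cl)Cl
Why: Known dichlorovinyl ether synthesis, in which K2CO3 turns trichloroethylene into dichloroacetylene in the flask and the phenoxide adds to it anti to give the E ether; the two carbons introduced become C1 and C2 of ring C.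

Step 4
Reactants: 6 2-{[(E)-1,2-dichloroethenyl]oxy}-1,3-dimethoxy-5-(2,4,6-trimethoxyphenoxy)benzene
Product: 9 2-(ethynyloxy)-1,3-dimethoxy-5-(2,4,6-trimethoxyphenoxy)benzene (A–B ynol ether), via chloroethynyl ether 7 (not isolated), via lithium acetylide 8 (not isolated)
Conditions: n-BuLi (2.2 equiv), THF, −78 to −40 °C; MeOH, −78 °C; cold work-up, used at once
Reagents that add atoms: none
Why: Known ynol ether synthesis from 1,2-dichlorovinyl ethers, in which one equivalent of n-BuLi eliminates HCl, a second exchanges the remaining chlorine for lithium, and the acetylide is protonated; the aryl ether cannot undergo the retro-ene loss of an alkyl ynol ether.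

Step 5
Reactants: 10 3,4,5-trimethoxyphenol; 11 3-bromo-4,5-dimethoxybenzaldehyde
Product: 12 3,4-dimethoxy-5-(3,4,5-trimethoxyphenoxy)benzaldehyde
Conditions: CuI (10 mol%), picolinic acid (20 mol%), K3PO4, DMSO, 90 °C, Ar
Reagents that add atoms: none
Why: Ullmann-type C–O coupling of an unhindered phenol with a mono-ortho-substituted aryl bromide whose non-enolisable formyl group is inert to K3PO4.

Step 6
Reactants: 12 3,4-dimethoxy-5-(3,4,5-trimethoxyphenoxy)benzaldehyde
Product: 14 3,4-dimethoxy-5-(3,4,5-trimethoxyphenoxy)phenol, via aryl formate 13 (not isolated)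
Conditions: mCPBA, CH2Cl2, 0 °C to rt; aq Na2S2O3; then K2CO3 (cat.), MeOH, rt, Ar
Reagents that add atoms: 3-chloroperoxybenzoic acid, OOC(=O)c1cccc(Cl)c1
Why: Dakin-type Baeyer–Villiger oxidation of a 3,4,5-trioxygenated benzaldehyde, whose para methoxy group favours aryl migration, followed by methanolysis of the formate.

Step 7
Reactants: 15 squaric acid (3,4-dihydroxycyclobut-3-ene-1,2-dione)
Product: 16 3,4-dichlorocyclobut-3-ene-1,2-dione (squaric dichloride)
Conditions: (COCl)2 (2.5 equiv), DMF (cat.), CH2Cl2, rt to reflux; sublimation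
Reagents that add atoms: oxalyl chloride, O=C(Cl)C(=O)Cl
Why: Vilsmeier-type chlorination, a standard preparation of this compound, turns the two vinylogous acid hydroxyls into vinylogous acid chlorides.

Step 8
Reactants: 16 3,4-dichlorocyclobut-3-ene-1,2-dione; 14 3,4-dimethoxy-5-(3,4,5-trimethoxyphenoxy)phenol
Product: 18 3-[3,4-dimethoxy-5-(3,4,5-trimethoxyphenoxy)phenoxy]-4-methoxycyclobut-3-ene-1,2-dione, via 3-chloro-4-methoxycyclobut-3-ene-1,2-dione 17 (not isolated)
Conditions: 16 (1.3 equiv), MeOH (1.3 equiv), iPr2NEt, CH2Cl2, −78 °C; then 14 (1.0 equiv), iPr2NEt, −78 to 0 °C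
Reagents that add atoms: methanol, CO
Why: Two successive addition–elimination substitutions at the vinylogous acid chloride carbons, in which the first methoxy group deactivates the second chloride enough for clean mono-substitution before the phenol is added.

Step 9
Reactants: 18 3-[3,4-dimethoxy-5-(3,4,5-trimethoxyphenoxy)phenoxy]-4-methoxycyclobut-3-ene-1,2-dione
Product: 19 2-[3,4-dimethoxy-5-(3,4,5-trimethoxyphenoxy)phenoxy]-4-hydroxy-3-methoxycyclobut-2-en-1-one (racemic)
Conditions: LiAlH(OtBu)3 (1.05 equiv), THF, −78 °C; aq NH4Cl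
Reagents that add atoms: none
Why: 1,2-Reduction of one squarate carbonyl by a bulky alkoxyaluminium hydride, known for dialkyl squarates, should take place at the carbonyl next to the methoxy-bearing carbon, since its vinylogous donor is the weaker aryloxy group and its flank is the smaller one; the new stereocentre is racemic and is lost in step 11.

Step 10
Reactants: 19 2-[3,4-dimethoxy-5-(3,4,5-trimethoxyphenoxy)phenoxy]-4-hydroxy-3-methoxycyclobut-2-en-1-one
Product: 20 2-[3,4-dimethoxy-5-(3,4,5-trimethoxyphenoxy)phenoxy]-3,4-dimethoxycyclobut-2-en-1-one (racemic)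
Conditions: MeI, Ag2O, 4 Å MS, CH2Cl2, rt, dark
Reagents that add atoms: iodomethane, CI
Why: Purdie methylation under nearly neutral conditions caps the hydroxyl, so that the vinylketene of step 11 cannot lactonise to a butenolide and the oxygen becomes the C4 methoxy group of ring C.

Step 11
Reactants: 20 2-[3,4-dimethoxy-5-(3,4,5-trimethoxyphenoxy)phenoxy]-3,4-dimethoxycyclobut-2-en-1-one; 9 2-(ethynyloxy)-1,3-dimethoxy-5-(2,4,6-trimethoxyphenoxy)benzene
Product: 25 2,3-dimethoxy-4-[3,4-dimethoxy-5-(3,4,5-trimethoxyphenoxy)phenoxy]-5-[2,6-dimethoxy-4-(2,4,6-trimethoxyphenoxy)phenoxy]phenol, via vinylketene 21 (not isolated), via 4-vinylcyclobutenone 22 (not isolated), via dienylketene 23 (not isolated), via cyclohexadienone 24 (not isolated)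
Conditions: 9 (1.5 equiv), toluene, 110 °C, Ar; 20 added slowly (high dilution)
Reagents that add atoms: none
Why: Proposed new method: heating should open 20 by conrotatory 4π cleavage of its C1–C4 bond (the 4-methoxy group turning outward) to the aryloxy(vinyl)ketene 21, whose carbonyl carbon is attacked by the nucleophilic CH terminus of ynol ether 9 in a regiospecific [2+2] cycloaddition to give 22; a second 4π opening (aryloxy outward, vinyl inward) gives dienylketene 23, 6π electrocyclisation gives dienone 24, and tautomerisation gives phenol 25. The closest known reaction types are the Danheiser benzannulation of cyclobutenones with alkoxy- and siloxyalkynes and the Moore rearrangement of squarate-derived 4-alkenylcyclobutenones; what is untested is the capture of a fully oxygenated, squarate-derived vinylketene by an outside alkyne and the use of an aryl ethynyl ether. Ring C is closed by the thermal 6π electrocyclisation of 23 (bond C3–C4), after the [2+2] step has made bonds C2–C3 and C1–C6, so that the two alkyne carbons end up inserted between the carbonyl carbon and the aryloxy-bearing carbon of 20. No stereocentre survives, because the sp3 carbons of 20, 22 and 24 all become aromatic carbons of ring C. The step needs one regiochemistry, and the polarity of the partners secures it: the ynol ether β-carbon bonds to the ketene carbonyl carbon, which puts H at C2, the ring B oxygen at C1 next to the ring D oxygen at C6 (the ketene α-carbon), the methoxy groups at C5 and C4 and the new hydroxyl at C3. It also needs capture by the alkyne to outrun ketene dimerisation and acylation of 25 by 21, which slow addition of 20 to an excess of 9 should favour.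

Step 12
Reactants: 25 2,3-dimethoxy-4-[3,4-dimethoxy-5-(3,4,5-trimethoxyphenoxy)phenoxy]-5-[2,6-dimethoxy-4-(2,4,6-trimethoxyphenoxy)phenoxy]phenol
Product: 26 CNP0154768.0, the tridecahydroxy pentaaryl ether
Conditions: BBr3 (excess), CH2Cl2, −78 °C to rt, Ar; ice-water quench
Reagents that add atoms: none
Why: Lewis-acid ether cleavage, in which bromide attacks the methyl carbon of each O–BBr3 adduct (SN2), should remove the twelve methyl groups, while the four diaryl ether bonds offer no sp3 carbon and should persist.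

**Compound list**

1 | 2,4,6-trimethoxyphenol | COc1cc(OC)c(O)c(OC)c1 | starting material
2 | 4-bromo-2,6-dimethoxybenzaldehyde | COc1cc(Br)cc(OC)c1C=O | starting material
3 | 2,6-dimethoxy-4-(2,4,6-trimethoxyphenoxy)benzaldehyde | COc1cc(OC)c(Oc2cc(OC)c(C=O)c(OC)c2)c(OC)c1 | intermediate
4 | 2,6-dimethoxy-4-(2,4,6-trimethoxyphenoxy)phenyl formate (not isolated) | COc1cc(OC)c(Oc2cc(OC)c(OC=O)c(OC)c2)c(OC)c1 | intermediate
5 | 2,6-dimethoxy-4-(2,4,6-trimethoxyphenoxy)phenol (A–B phenol) | COc1cc(OC)c(Oc2cc(OC)c(O)c(OC)c2)c(OC)c1 | intermediate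
6 | 2-{[(E)-1,2-dichloroethenyl]oxy}-1,3-dimethoxy-5-(2,4,6-trimethoxyphenoxy)benzene | COc1cc(OC)c(Oc2cc(OC)c(O/C(Cl)=C\Cl)c(OC)c2)c(OC)c1 | intermediate
7 | 2-[(chloroethynyl)oxy]-1,3-dimethoxy-5-(2,4,6-trimethoxyphenoxy)benzene (not isolated) | COc1cc(OC)c(Oc2cc(OC)c(OC#CCl)c(OC)c2)c(OC)c1 | intermediate
8 | lithium {[2,6-dimethoxy-4-(2,4,6-trimethoxyphenoxy)phenoxy]ethynide} (not isolated) | COc1cc(OC)c(Oc2cc(OC)c(OC#C[Li])c(OC)c2)c(OC)c1 | intermediate
9 | 2-(ethynyloxy)-1,3-dimethoxy-5-(2,4,6-trimethoxyphenoxy)benzene (A–B ynol ether) | COc1cc(OC)c(Oc2cc(OC)c(OC#C)c(OC)c2)c(OC)c1 | intermediate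
10 | 3,4,5-trimethoxyphenol | COc1cc(O)cc(OC)c1OC | starting material
11 | 3-bromo-4,5-dimethoxybenzaldehyde | COc1cc(C=O)cc(Br)c1OC | starting material
12 | 3,4-dimethoxy-5-(3,4,5-trimethoxyphenoxy)benzaldehyde | COc1cc(C=O)cc(Oc2cc(OC)c(OC)c(OC)c2)c1OC | intermediate
13 | 3,4-dimethoxy-5-(3,4,5-trimethoxyphenoxy)phenyl formate (not isolated) | COc1cc(OC=O)cc(Oc2cc(OC)c(OC)c(OC)c2)c1OC | intermediate
14 | 3,4-dimethoxy-5-(3,4,5-trimethoxyphenoxy)phenol (D–E phenol) | COc1cc(O)cc(Oc2cc(OC)c(OC)c(OC)c2)c1OC | intermediate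
15 | squaric acid (3,4-dihydroxycyclobut-3-ene-1,2-dione) | OC1=C(O)C(=O)C1=O | starting material
16 | 3,4-dichlorocyclobut-3-ene-1,2-dione | ClC1=C(Cl)C(=O)C1=O | intermediate
17 | 3-chloro-4-methoxycyclobut-3-ene-1,2-dione (not isolated) | COC1=C(Cl)C(=O)C1=O | intermediate
18 | 3-[3,4-dimethoxy-5-(3,4,5-trimethoxyphenoxy)phenoxy]-4-methoxycyclobut-3-ene-1,2-dione | COC1=C(Oc2cc(OC)c(OC)c(Oc3cc(OC)c(OC)c(OC)c3)c2)C(=O)C1=O | intermediate
19 | 2-[3,4-dimethoxy-5-(3,4,5-trimethoxyphenoxy)phenoxy]-4-hydroxy-3-methoxycyclobut-2-en-1-one (racemic) | COC1=C(Oc2cc(OC)c(OC)c(Oc3cc(OC)c(OC)c(OC)c3)c2)C(=O)C1O | intermediate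
20 | 2-[3,4-dimethoxy-5-(3,4,5-trimethoxyphenoxy)phenoxy]-3,4-dimethoxycyclobut-2-en-1-one (racemic) | COC1=C(Oc2cc(OC)c(OC)c(Oc3cc(OC)c(OC)c(OC)c3)c2)C(=O)C1OC | intermediate
21 | (Z)-2-[3,4-dimethoxy-5-(3,4,5-trimethoxyphenoxy)phenoxy]-3,4-dimethoxybuta-1,3-dien-1-one, the vinylketene (not isolated) | CO/C=C(\OC)C(=C=O)Oc1cc(OC)c(OC)c(Oc2cc(OC)c(OC)c(OC)c2)c1 | intermediate
22 | 4-[(Z)-1,2-dimethoxyethenyl]-4-[3,4-dimethoxy-5-(3,4,5-trimethoxyphenoxy)phenoxy]-3-[2,6-dimethoxy-4-(2,4,6-trimethoxyphenoxy)phenoxy]cyclobut-2-en-1-one (racemic, not isolated) | O=C1C=C(Oc2c(OC)cc(Oc3c(OC)cc(OC)cc3OC)cc2OC)C1(Oc2cc(OC)c(OC)c(Oc3cc(OC)c(OC)c(OC)c3)c2)C(/OC)=C/OC | intermediate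
23 | (3Z,5Z)-4-[3,4-dimethoxy-5-(3,4,5-trimethoxyphenoxy)phenoxy]-3-[2,6-dimethoxy-4-(2,4,6-trimethoxyphenoxy)phenoxy]-5,6-dimethoxyhexa-1,3,5-trien-1-one, the dienylketene (not isolated) | O=C=C/C(Oc1c(OC)cc(Oc2c(OC)cc(OC)cc2OC)cc1OC)=C(Oc1cc(OC)c(OC)c(Oc2cc(OC)c(OC)c(OC)c2)c1)\C(OC)=C\OC | intermediate
24 | 4-[3,4-dimethoxy-5-(3,4,5-trimethoxyphenoxy)phenoxy]-3-[2,6-dimethoxy-4-(2,4,6-trimethoxyphenoxy)phenoxy]-5,6-dimethoxycyclohexa-2,4-dien-1-one (racemic, not isolated) | O=C1C=C(Oc2c(OC)cc(Oc3c(OC)cc(OC)cc3OC)cc2OC)C(Oc2cc(OC)c(OC)c(Oc3cc(OC)c(OC)c(OC)c3)c2)=C(OC)C1OC | intermediate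
25 | 2,3-dimethoxy-4-[3,4-dimethoxy-5-(3,4,5-trimethoxyphenoxy)phenoxy]-5-[2,6-dimethoxy-4-(2,4,6-trimethoxyphenoxy)phenoxy]phenol | COc1cc(OC)c(Oc2cc(OC)c(Oc3cc(O)c(OC)c(OC)c3Oc3cc(OC)c(OC)c(Oc4cc(OC)c(OC)c(OC)c4)c3)c(OC)c2)c(OC)c1 | intermediate
26 | CNP0154768.0, the tridecahydroxy pentaaryl ether | Oc1cc(O)c(Oc2cc(O)c(Oc3cc(O)c(O)c(O)c3Oc3cc(O)c(O)c(Oc4cc(O)c(O)c(O)c4)c3)c(O)c2)c(O)c1 | target

Total step count: 12. Longest linear sequence: 7 steps (steps 5, 6, 8, 9, 10, 11, 12).

**Steps most likely to fail**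

**Step 11.** The vinylketene may reclose, dimerise or acylate the product phenol faster than the alkyne captures it. Ring C would then be made by the intramolecular, well-precedented form of the same chemistry, setting out from 9 and 14.
- Radical hydrostannylation of 9 (Bu3SnH, AIBN) would give the (Z)-vinylstannane F1.
- Tin–lithium exchange (n-BuLi, THF, −78 °C) would give the vinyllithium F2, which would add to commercial dimethyl squarate F3.
- Trapping of the alkoxide with MeOTf would give the 4-alkenyl-4-methoxycyclobutenone F4.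
- Thermolysis (toluene, 110 °C, Moore rearrangement) would give the phenol F5, whose free hydroxyl sits at C6 of ring C.
- 14 would be turned into its aryl triflate F6 (Tf2O, pyridine).
- A palladium-catalysed C–O coupling of F5 with F6 (Pd(OAc)2, t-BuXPhos, K3PO4, toluene, 100 °C) would give the tridecamethyl ether F7.
- The conditions of step 12 would take F7 to the target 26, where the fallback rejoins the route.

**Step 9.** The hydride may attack the other carbonyl group, or displace the aryloxide by conjugate addition. The regiochemistry would then be fixed by symmetry, setting out from 16 and 14.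
- 16 with two equivalents of 14 (iPr2NEt, CH2Cl2) would give the bis(aryl) squarate F8.
- LiAlH(OtBu)3 would give the hydroxycyclobutenone F9, with no choice of carbonyl.
- MeI and Ag2O would give the methyl ether F10.
- One equivalent of NaOMe in MeOH–THF at −40 °C would exchange only the aryloxy group at C3, the vinylogous ester position, by addition–elimination.
- This returns to the route at 20 and releases 14 for reuse.

**Step 4.** The terminal ynol ether may be lost by hydration or oligomerisation during work-up and storage. The alkyne terminus would then be kept masked, setting out from 8.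
- The lithium acetylide 8 would be trapped in the same flask with Me3SiCl to give the storable silyl ynol ether F11.
- F11 would take the place of 9 in step 11 and should give the 6-silylphenol F12.
- Ipso-protodesilylation (CF3CO2H, CH2Cl2, 0 °C) would return to the route at 25.

**Further compounds**

F1 | step 11 | (Z)-tributyl{2-[2,6-dimethoxy-4-(2,4,6-trimethoxyphenoxy)phenoxy]ethenyl}stannane | CCCC[Sn](CCCC)(CCCC)/C=C\Oc1c(OC)cc(Oc2c(OC)cc(OC)cc2OC)cc1OC
F2 | step 11 | (Z)-{2-[2,6-dimethoxy-4-(2,4,6-trimethoxyphenoxy)phenoxy]ethenyl}lithium | [Li]/C=C\Oc1c(OC)cc(Oc2c(OC)cc(OC)cc2OC)cc1OC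
F3 | step 11 | 3,4-dimethoxycyclobut-3-ene-1,2-dione (dimethyl squarate) | COC1=C(OC)C(=O)C1=O
F4 | step 11 | 4-{(Z)-2-[2,6-dimethoxy-4-(2,4,6-trimethoxyphenoxy)phenoxy]ethenyl}-2,3,4-trimethoxycyclobut-2-en-1-one (racemic) | COC1=C(OC)C(OC)(/C=C\Oc2c(OC)cc(Oc3c(OC)cc(OC)cc3OC)cc2OC)C1=O
F5 | step 11 | 2,3,4-trimethoxy-6-[2,6-dimethoxy-4-(2,4,6-trimethoxyphenoxy)phenoxy]phenol | COc1cc(Oc2c(OC)cc(Oc3c(OC)cc(OC)cc3OC)cc2OC)c(O)c(OC)c1OC
F6 | step 11 | 3,4-dimethoxy-5-(3,4,5-trimethoxyphenoxy)phenyl trifluoromethanesulfonate | COc1cc(OS(=O)(=O)C(F)(F)F)cc(Oc2cc(OC)c(OC)c(OC)c2)c1OC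
F7 | step 11 | tridecamethyl ether of the target | COc1cc(OC)c(Oc2cc(OC)c(Oc3cc(OC)c(OC)c(OC)c3Oc3cc(OC)c(OC)c(Oc4cc(OC)c(OC)c(OC)c4)c3)c(OC)c2)c(OC)c1
F8 | step 9 | 3,4-bis[3,4-dimethoxy-5-(3,4,5-trimethoxyphenoxy)phenoxy]cyclobut-3-ene-1,2-dione | O=C1C(=O)C(Oc2cc(OC)c(OC)c(Oc3cc(OC)c(OC)c(OC)c3)c2)=C1Oc1cc(OC)c(OC)c(Oc2cc(OC)c(OC)c(OC)c2)c1
F9 | step 9 | 2,3-bis[3,4-dimethoxy-5-(3,4,5-trimethoxyphenoxy)phenoxy]-4-hydroxycyclobut-2-en-1-one (racemic) | O=C1C(Oc2cc(OC)c(OC)c(Oc3cc(OC)c(OC)c(OC)c3)c2)=C(Oc2cc(OC)c(OC)c(Oc3cc(OC)c(OC)c(OC)c3)c2)C1O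
F10 | step 9 | 2,3-bis[3,4-dimethoxy-5-(3,4,5-trimethoxyphenoxy)phenoxy]-4-methoxycyclobut-2-en-1-one (racemic) | O=C1C(Oc2cc(OC)c(OC)c(Oc3cc(OC)c(OC)c(OC)c3)c2)=C(Oc2cc(OC)c(OC)c(Oc3cc(OC)c(OC)c(OC)c3)c2)C1OC
F11 | step 4 | ({[2,6-dimethoxy-4-(2,4,6-trimethoxyphenoxy)phenoxy]ethynyl})trimethylsilane | C[Si](C)(C)C#COc1c(OC)cc(Oc2c(OC)cc(OC)cc2OC)cc1OC
F12 | step 4 | 2,3-dimethoxy-4-[3,4-dimethoxy-5-(3,4,5-trimethoxyphenoxy)phenoxy]-5-[2,6-dimethoxy-4-(2,4,6-trimethoxyphenoxy)phenoxy]-6-(trimethylsilyl)phenol | COc1cc(OC)c(Oc2cc(OC)c(Oc3c([Si](C)(C)C)c(O)c(OC)c(OC)c3Oc3cc(OC)c(OC)c(Oc4cc(OC)c(OC)c(OC)c4)c3)c(OC)c2)c(OC)c1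
A1 | direct plan | 4,5-difluoro-3-methoxyphthalaldehyde | COc1c(F)c(F)cc(C=O)c1C=O
A2 | direct plan | 2,6-dimethoxy-4-(2,4,6-trimethoxyphenoxy)phenol | COc1cc(OC)c(Oc2cc(OC)c(O)c(OC)c2)c(OC)c1
A3 | direct plan | 3,4-dimethoxy-5-(3,4,5-trimethoxyphenoxy)phenol | COc1cc(O)cc(Oc2cc(OC)c(OC)c(OC)c2)c1OC
A4 | direct plan | 4-[3,4-dimethoxy-5-(3,4,5-trimethoxyphenoxy)phenoxy]-5-[2,6-dimethoxy-4-(2,4,6-trimethoxyphenoxy)phenoxy]-3-methoxybenzene-1,2-dicarbaldehyde | COc1cc(OC)c(Oc2cc(OC)c(Oc3cc(C=O)c(C=O)c(OC)c3Oc3cc(OC)c(OC)c(Oc4cc(OC)c(OC)c(OC)c4)c3)c(OC)c2)c(OC)c1
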